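**Retrosynthetic overview**
Feature: the only ring of the target is a benzene ring of the 4-methoxyphenol type. Its C–OH carbon lies between the acyl-bearing and the sec-alkyl-bearing ring carbons, and the para C–OMe carbon lies between two ring CH. A chromium alkenyl(methoxy)carbene (C–OMe, CH, C-acyl), one CO ligand (C–OH) and a terminal alkyne (C-alkyl, CH) assemble exactly this pattern.
Side arms: the benzylic CH(CH3)CH2CH2CH= unit is C3–C6 of (R)-citronellal and enters as the alkyne; the aryl C(=O)–CH=CH–CH unit is a 2-furyl ring in masked form.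
Disconnections, backwards: acidolysis of three tert-butyl groups; C4=C5 of the trienoate by vinylogous Horner–Wadsworth–Emmons olefination; the ketoenal by oxidative furan opening; the enoate by cross-metathesis at the isopropylidene end; the arene by Dötz benzannulation.
Ring order: the furan is bought (furfural), the benzene ring is built next to it in step 4, and the furan is opened in step 7, so only the benzene ring remains.

Key step: step 4

Assumption: the purchased (R)-citronellal is of high enantiomeric purity, because no later step can raise the enantiomeric purity.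

Step 1
Reactants: 1 (R)-citronellal
Product: 3 (R)-3,7-dimethyloct-6-en-1-yne, via enol nonaflate 2 (not isolated)
Conditions: n-C4F9SO2F (1.3 equiv), tBuN=P(pyrrolidin-1-yl)3 (BTPP, 2.5 equiv, added slowly), DMF, −20 °C → rt; pentane extraction
Reagents that add atoms: nonafluorobutane-1-sulfonyl fluoride, FS(=O)(=O)C(F)(F)C(F)(F)C(F)(F)C(F)(F)F (its C4F9SO2 group stands in 2 only; nothing of it remains in 3)
Why: Nonaflation–elimination of an enolisable aldehyde: the phosphazene base enolises 1 beside the sulfonyl fluoride, the enolate is trapped on oxygen as 2, and a second equivalent of base eliminates nonaflate, so CH2–CHO becomes C≡CH with no change in carbon count, under non-acidic conditions that avoid the carbonyl-ene cyclisation of citronellal and are too mild to shift the triple bond to the allene, which leaves the stereocentre (β to the aldehyde, now propargylic) unchanged.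

Step 2
Reactants: 4 chromium hexacarbonyl, Cr(CO)6
Product: 6 pentacarbonyl[methoxy(methyl)carbene]chromium, via lithium acyl chromate 5 (not isolated)
Conditions: MeLi, Et2O, 0 °C → rt; evaporate; then Me3OBF4, H2O, 0 °C; pentane extraction
Reagents that add atoms: methyllithium, [Li]C; trimethyloxonium tetrafluoroborate, C[O+](C)C.F[B-](F)(F)F
Why: Fischer carbene synthesis: the organolithium adds to a CO ligand to give acyl chromate 5, and the hard oxonium salt methylates it on oxygen.

Step 3
Reactants: 6 pentacarbonyl[methoxy(methyl)carbene]chromium; 7 furfural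
Product: 8 pentacarbonyl[(2E)-3-(furan-2-yl)-1-methoxyprop-2-en-1-ylidene]chromium
Conditions: 7 (1.5 equiv), Et3N (4 equiv), Me3SiCl (3 equiv), Et2O, rt
Reagents that add atoms: none
Why: Aldol condensation of a Fischer carbene complex: the methyl protons next to the carbene carbon are acidic enough for Et3N, the chlorosilane activates the aldehyde and turns the aldol oxygen into a leaving group, and E1cB elimination gives the fully conjugated E alkene.

Step 4
Reactants: 3 (R)-3,7-dimethyloct-6-en-1-yne; 8 pentacarbonyl[(2E)-3-(furan-2-yl)-1-methoxyprop-2-en-1-ylidene]chromium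
Product: 10 2-(furan-2-yl)-4-methoxy-6-[(2R)-6-methylhept-5-en-2-yl]phenol, via arene Cr(CO)3 complex 9 (not isolated)
Conditions: 3 (1.5 equiv), THF (0.05 M in 8), 50 °C, argon; then Et2O, air, daylight, rt; filtration through silica
Reagents that add atoms: none
Why: This is a Dötz benzannulation, the established reaction of alkenyl(alkoxy)carbene complexes of zerovalent chromium with terminal alkynes to give 4-alkoxyphenols. Warm THF expels one cis CO ligand from 8, alkyne 3 takes the free site and inserts into the Cr=C bond so that its CH end bonds to the carbene carbon, and a CO ligand then migrates to the new carbene carbon (the one bearing the sec-alkyl group) to give a chromium-bound dienylketene. The benzene ring closes by 6π electrocyclisation between the ketene carbon and the furyl-bearing vinyl carbon, and enolisation of the cyclohexadienone gives the phenol as its Cr(CO)3 complex 9, from which air and light remove the metal without oxidising the hydroquinone monoether (a strong oxidant such as (NH4)2Ce(NO3)6 would give the quinone). No stereocentre is made: the propargylic C–H of 3 takes no part and becomes the benzylic (R) centre unchanged. The regioselectivity needed (sec-alkyl next to C–OH, H next to C–OMe) follows from the large size difference between H and the branched substituent of the terminal alkyne. The chemoselectivity needed is CO insertion ahead of cyclopropanation or metathesis of the tethered alkene by the vinylcarbene intermediate, and it is helped by the hindered trisubstituted alkene, the donor solvent and the strong bias of chromium alkenylcarbenes for phenol formation; the furan is only a substituent on the vinyl carbon and is not engaged.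

Step 5
Reactants: 10 2-(furan-2-yl)-4-methoxy-6-[(2R)-6-methylhept-5-en-2-yl]phenol
Product: 11 tert-butyl 2-(furan-2-yl)-4-methoxy-6-[(2R)-6-methylhept-5-en-2-yl]phenyl carbonate
Conditions: Boc2O (1.5 equiv), DMAP (0.2 equiv), MeCN, rt
Reagents that add atoms: di-tert-butyl dicarbonate, CC(C)(C)OC(=O)OC(=O)OC(C)(C)C
Why: DMAP-catalysed O-acylation masks the phenol, which would otherwise be attacked by singlet oxygen, quench the later carbanion and add to the enone, with a group that leaves in the same acid step as the esters.

Step 6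
Reactants: 11 tert-butyl 2-(furan-2-yl)-4-methoxy-6-[(2R)-6-methylhept-5-en-2-yl]phenyl carbonate; 12 tert-butyl acrylate
Product: 13 tert-butyl (2E,6R)-6-[2-(tert-butoxycarbonyloxy)-3-(furan-2-yl)-5-methoxyphenyl]hept-2-enoate
Conditions: 12 (5 equiv), second-generation Hoveyda–Grubbs catalyst RuCl2(H2IMes)(=CH-C6H4-2-OiPr) (5 mol %), CH2Cl2, 40 °C, argon sweep
Reagents that add atoms: none
Why: Olefin cross-metathesis of an isopropylidene alkene that does not homodimerise with an electron-poor acrylate, as known for citronellyl-type chains, is driven by loss of volatile isobutene and gives the E enoate under thermodynamic control, while furan, carbonate and stereocentre are untouched.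

Step 7
Reactants: 13 tert-butyl (2E,6R)-6-[2-(tert-butoxycarbonyloxy)-3-(furan-2-yl)-5-methoxyphenyl]hept-2-enoate
Product: 15 tert-butyl (2E,6R)-6-{2-(tert-butoxycarbonyloxy)-5-methoxy-3-[(2Z)-4-oxobut-2-enoyl]phenyl}hept-2-enoate, via furan endoperoxide 14 (not isolated)
Conditions: O2, tetraphenylporphyrin (cat.), visible light, CH2Cl2, −78 °C; then Me2S, −78 °C → rt
Reagents that add atoms: dioxygen, O=O
Why: [4+2] cycloaddition of singlet oxygen to the furan, the only electron-rich diene left now that the trisubstituted alkene is an inert enoate and the phenol is acylated, gives endoperoxide 14, and reduction of its O–O bond by the sulfide collapses it to the cis ene-dicarbonyl, with the aryl ketone at the former furan C2 and the aldehyde at C5.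

Step 8
Reactants: 15 tert-butyl (2E,6R)-6-{2-(tert-butoxycarbonyloxy)-5-methoxy-3-[(2Z)-4-oxobut-2-enoyl]phenyl}hept-2-enoate
Product: 16 tert-butyl (2E,6R)-6-{2-(tert-butoxycarbonyloxy)-5-methoxy-3-[(2E)-4-oxobut-2-enoyl]phenyl}hept-2-enoate
Conditions: pyridine (0.3 equiv), CH2Cl2, rt, dark
Reagents that add atoms: none
Why: Nucleophile-catalysed Z to E isomerisation of an ene-dicarbonyl (reversible conjugate addition of pyridine, bond rotation, expulsion) runs downhill to the less strained, fully conjugated E isomer and is mild enough for the carbonate and ester.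

Step 9
Reactants: 17 tert-butyl crotonate
Product: 18 tert-butyl (E)-4-bromobut-2-enoate
Conditions: NBS (1.05 equiv), AIBN (cat.), PhCF3, reflux
Reagents that add atoms: N-bromosuccinimide, O=C1CCC(=O)N1Br
Why: Wohl–Ziegler radical bromination takes the only allylic C–H position, and the conjugated E geometry is kept.

Step 10
Reactants: 18 tert-butyl (E)-4-bromobut-2-enoate
Product: 19 tert-butyl (E)-4-(diethoxyphosphoryl)but-2-enoate
Conditions: P(OEt)3 (1.2 equiv), neat, 120 °C, EtBr distilled off
Reagents that add atoms: triethyl phosphite, CCOP(OCC)OCC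
Why: In this Michaelis–Arbuzov reaction, SN2 attack of phosphorus on the primary allylic bromide is followed by dealkylation of the phosphonium salt by bromide.

Step 11
Reactants: 16 tert-butyl (2E,6R)-6-{2-(tert-butoxycarbonyloxy)-5-methoxy-3-[(2E)-4-oxobut-2-enoyl]phenyl}hept-2-enoate; 19 tert-butyl (E)-4-(diethoxyphosphoryl)but-2-enoate
Product: 21 tert-butyl (2E,4E,6E)-8-{2-(tert-butoxycarbonyloxy)-3-[(2R,5E)-7-tert-butoxy-7-oxohept-5-en-2-yl]-5-methoxyphenyl}-8-oxoocta-2,4,6-trienoate, via lithiated phosphonate 20 (not isolated)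
Conditions: 19 (1.2 equiv), LiN(SiMe3)2 (1.1 equiv), THF, −78 °C; then 16, −78 → −30 °C; pH 7 buffer quench, dark
Reagents that add atoms: lithium bis(trimethylsilyl)amide, [Li+].C[Si](C)(C)[N-][Si](C)(C)C (its lithium stands in 20 only)
Why: Vinylogous Horner–Wadsworth–Emmons olefination: the stabilised anion 20 reacts through the carbon next to phosphorus with the aldehyde, which is far more electrophilic and less hindered than the ortho-substituted aryl ketone, and reversible addition followed by syn elimination sets the new C4=C5 bond E, any minor Z isomer being open to equilibration with a trace of iodine.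

Step 12
Reactants: 21 tert-butyl (2E,4E,6E)-8-{2-(tert-butoxycarbonyloxy)-3-[(2R,5E)-7-tert-butoxy-7-oxohept-5-en-2-yl]-5-methoxyphenyl}-8-oxoocta-2,4,6-trienoate
Product: 22 (2E,4E,6E)-8-{3-[(2R,5E)-6-carboxyhex-5-en-2-yl]-2-hydroxy-5-methoxyphenyl}-8-oxoocta-2,4,6-trienoic acid (CNP0274934.1)
Conditions: CF3CO2H/CH2Cl2 (1:3), anisole (10 equiv), 0 °C → rt, dark; evaporation with toluene, no basic wash
Reagents that add atoms: none
Why: Acidolysis by tert-butyl cation loss cleaves both esters and the aryl carbonate (which then decarboxylates) in one operation, anisole keeps the cations off the electron-rich ring, hydride donors and thiols are left out because they would reduce or add to the trienone, and the short cold exposure without base keeps the ortho-hydroxyaryl trienone from closing to a chromanone and the polyene from isomerising.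

**Compound list**
1 | (R)-citronellal, (3R)-3,7-dimethyloct-6-enal | O=CC[C@H](C)CCC=C(C)C | starting material
2 | (3R)-3,7-dimethylocta-1,6-dien-1-yl nonafluorobutane-1-sulfonate (E/Z mixture at C1=C2) | FC(F)(F)C(F)(F)C(F)(F)C(F)(F)S(=O)(=O)OC=C[C@H](C)CCC=C(C)C | intermediate
3 | (R)-3,7-dimethyloct-6-en-1-yne | C#C[C@H](C)CCC=C(C)C | intermediate
4 | chromium hexacarbonyl, Cr(CO)6 | O=C=[Cr](=C=O)(=C=O)(=C=O)(=C=O)=C=O | starting material
5 | lithium acetylpentacarbonylchromate, Li[(CO)5CrC(O)CH3] | [Li+].CC([O-])=[Cr](=C=O)(=C=O)(=C=O)(=C=O)=C=O | intermediate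
6 | pentacarbonyl[methoxy(methyl)carbene]chromium | COC(C)=[Cr](=C=O)(=C=O)(=C=O)(=C=O)=C=O | intermediate
7 | furfural | O=Cc1ccco1 | starting material
8 | pentacarbonyl[(2E)-3-(furan-2-yl)-1-methoxyprop-2-en-1-ylidene]chromium | COC(/C=C/c1ccco1)=[Cr](=C=O)(=C=O)(=C=O)(=C=O)=C=O | intermediate
9 | tricarbonyl(η6-arene)chromium complex of 10 (both faces; the η6 bond is written as a dot) | COc1cc(-c2ccco2)c(O)c([C@H](C)CCC=C(C)C)c1.O=C=[Cr](=C=O)=C=O | intermediate
10 | 2-(furan-2-yl)-4-methoxy-6-[(2R)-6-methylhept-5-en-2-yl]phenol | COc1cc(-c2ccco2)c(O)c([C@H](C)CCC=C(C)C)c1 | intermediate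
11 | tert-butyl 2-(furan-2-yl)-4-methoxy-6-[(2R)-6-methylhept-5-en-2-yl]phenyl carbonate | COc1cc(-c2ccco2)c(OC(=O)OC(C)(C)C)c([C@H](C)CCC=C(C)C)c1 | intermediate
12 | tert-butyl acrylate | C=CC(=O)OC(C)(C)C | starting material
13 | tert-butyl (2E,6R)-6-[2-(tert-butoxycarbonyloxy)-3-(furan-2-yl)-5-methoxyphenyl]hept-2-enoate | COc1cc(-c2ccco2)c(OC(=O)OC(C)(C)C)c([C@H](C)CC/C=C/C(=O)OC(C)(C)C)c1 | intermediate
14 | 1-aryl-2,3,7-trioxabicyclo[2.2.1]hept-5-ene from 13 (bridgehead centres formed on both faces) | COc1cc(C23C=CC(O2)OO3)c(OC(=O)OC(C)(C)C)c([C@H](C)CC/C=C/C(=O)OC(C)(C)C)c1 | intermediate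
15 | tert-butyl (2E,6R)-6-{2-(tert-butoxycarbonyloxy)-5-methoxy-3-[(2Z)-4-oxobut-2-enoyl]phenyl}hept-2-enoate | COc1cc(C(=O)/C=C\C=O)c(OC(=O)OC(C)(C)C)c([C@H](C)CC/C=C/C(=O)OC(C)(C)C)c1 | intermediate
16 | tert-butyl (2E,6R)-6-{2-(tert-butoxycarbonyloxy)-5-methoxy-3-[(2E)-4-oxobut-2-enoyl]phenyl}hept-2-enoate | COc1cc(C(=O)/C=C/C=O)c(OC(=O)OC(C)(C)C)c([C@H](C)CC/C=C/C(=O)OC(C)(C)C)c1 | intermediate
17 | tert-butyl crotonate | C/C=C/C(=O)OC(C)(C)C | starting material
18 | tert-butyl (E)-4-bromobut-2-enoate | BrC/C=C/C(=O)OC(C)(C)C | intermediate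
19 | tert-butyl (E)-4-(diethoxyphosphoryl)but-2-enoate | CCOP(=O)(OCC)C/C=C/C(=O)OC(C)(C)C | intermediate
20 | lithium salt of the carbanion of 19 | [Li+].CCOP(=O)(OCC)[CH-]/C=C/C(=O)OC(C)(C)C | intermediate
21 | tert-butyl (2E,4E,6E)-8-{2-(tert-butoxycarbonyloxy)-3-[(2R,5E)-7-tert-butoxy-7-oxohept-5-en-2-yl]-5-methoxyphenyl}-8-oxoocta-2,4,6-trienoate | COc1cc(C(=O)/C=C/C=C/C=C/C(=O)OC(C)(C)C)c(OC(=O)OC(C)(C)C)c([C@H](C)CC/C=C/C(=O)OC(C)(C)C)c1 | intermediate
22 | (2E,4E,6E)-8-{3-[(2R,5E)-6-carboxyhex-5-en-2-yl]-2-hydroxy-5-methoxyphenyl}-8-oxoocta-2,4,6-trienoic acid | COc1cc(C(=O)/C=C/C=C/C=C/C(=O)O)c(O)c([C@H](C)CC/C=C/C(=O)O)c1 | target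

**Step count**
- Total step count: 12.
- Longest linear sequence: 9 steps from Cr(CO)6 (steps 2, 3, 4, 5, 6, 7, 8, 11, 12). The citronellal branch joins after 1 step and the phosphonate branch after 2 steps.

**Three steps most likely to fail**

Step 4.
- What may go wrong: the vinylcarbene intermediate is captured by the tethered alkene (intramolecular cyclopropanation or enyne metathesis) before CO can insert, so the arene does not form cleanly.
- Fallback (from 3, back at 13): the alkene is removed from the alkyne partner, and the enoate is made by Wittig olefination in place of metathesis. Ozonolysis of 3 with one equivalent of ozone (CH2Cl2, −78 °C, then Me2S) should give (4R)-4-methylhex-5-ynal F1, because the trisubstituted alkene reacts far faster than the terminal alkyne. HC(OMe)3 and catalytic pyridinium tosylate in MeOH turn this aldehyde into (3R)-6,6-dimethoxy-3-methylhex-1-yne F2. Benzannulation of this alkyne with 8 under the conditions of step 4 goes by way of the acetal-bearing arene tricarbonylchromium complex F3 to 2-[(2R)-5,5-dimethoxypentan-2-yl]-6-(furan-2-yl)-4-methoxyphenol F4. Boc2O and DMAP give tert-butyl 2-[(2R)-5,5-dimethoxypentan-2-yl]-6-(furan-2-yl)-4-methoxyphenyl carbonate F5. Pyridinium tosylate in wet acetone frees tert-butyl 2-(furan-2-yl)-4-methoxy-6-[(2R)-5-oxopentan-2-yl]phenyl carbonate F6. Ph3P=CHCO2tBu (CH2Cl2, rt) then gives 13, so step 6 is no longer needed.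

Step 11.
- What may go wrong: conjugate addition of the phosphonate carbanion to the doubly activated alkene, attack on the aryl carbonate, or poor E/Z control at the new double bond.
- Fallback (from 16, back at 21): the four carbons are added two at a time with neutral stabilised ylides, so no strong base or metalated carbanion is present. Ph3P=CHCHO (1 equiv, toluene, rt to 40 °C) reacts at the aldehyde to give tert-butyl (2E,6R)-6-{2-(tert-butoxycarbonyloxy)-5-methoxy-3-[(2E,4E)-6-oxohexa-2,4-dienoyl]phenyl}hept-2-enoate F7. Ph3P=CHCO2tBu (CH2Cl2, rt) then closes the trienoate to 21.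

Step 7.
- What may go wrong: rearrangement or further oxidation of the endoperoxide (loss of the C5–H to a hydroxybutenolide, acyl migration) before the sulfide reduces it, or slow uptake of singlet oxygen by the twisted aryl furan.
- Fallback (from 13, back at 15): the peroxide route is replaced by a two-electron oxidative 2,5-dimethoxylation of the furan (Br2, Na2CO3, MeOH/Et2O, −40 °C). This gives tert-butyl (2E,6R)-6-[2-(tert-butoxycarbonyloxy)-3-(2,5-dimethoxy-2,5-dihydrofuran-2-yl)-5-methoxyphenyl]hept-2-enoate F8 as a storable mixture of diastereomers. Mild hydrolysis of this bis-acetal (pyridinium tosylate, wet acetone, rt) releases 15, which goes on to step 8.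

**Further compounds**
F1 | step 4 | (4R)-4-methylhex-5-ynal | C#C[C@H](C)CCC=O
F2 | step 4 | (3R)-6,6-dimethoxy-3-methylhex-1-yne | C#C[C@H](C)CCC(OC)OC
F3 | step 4 | tricarbonyl{η6-2-[(2R)-5,5-dimethoxypentan-2-yl]-6-(furan-2-yl)-4-methoxyphenol}chromium (η6 bond written as a dot) | COc1cc(-c2ccco2)c(O)c([C@H](C)CCC(OC)OC)c1.O=C=[Cr](=C=O)=C=O
F4 | step 4 | 2-[(2R)-5,5-dimethoxypentan-2-yl]-6-(furan-2-yl)-4-methoxyphenol | COc1cc(-c2ccco2)c(O)c([C@H](C)CCC(OC)OC)c1
F5 | step 4 | tert-butyl 2-[(2R)-5,5-dimethoxypentan-2-yl]-6-(furan-2-yl)-4-methoxyphenyl carbonate | COc1cc(-c2ccco2)c(OC(=O)OC(C)(C)C)c([C@H](C)CCC(OC)OC)c1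
F6 | step 4 | tert-butyl 2-(furan-2-yl)-4-methoxy-6-[(2R)-5-oxopentan-2-yl]phenyl carbonate | COc1cc(-c2ccco2)c(OC(=O)OC(C)(C)C)c([C@H](C)CCC=O)c1
F7 | step 11 | tert-butyl (2E,6R)-6-{2-(tert-butoxycarbonyloxy)-5-methoxy-3-[(2E,4E)-6-oxohexa-2,4-dienoyl]phenyl}hept-2-enoate | COc1cc(C(=O)/C=C/C=C/C=O)c(OC(=O)OC(C)(C)C)c([C@H](C)CC/C=C/C(=O)OC(C)(C)C)c1
F8 | step 7 | tert-butyl (2E,6R)-6-[2-(tert-butoxycarbonyloxy)-3-(2,5-dimethoxy-2,5-dihydrofuran-2-yl)-5-methoxyphenyl]hept-2-enoate | COc1cc(C2(OC)C=CC(OC)O2)c(OC(=O)OC(C)(C)C)c([C@H](C)CC/C=C/C(=O)OC(C)(C)C)c1
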